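## Analysis of the target

The target is 2-[(3R,5R)-3,5-dimethyl-5-[(2R,7E,11E)-2-methyl-12-phenyldodeca-7,11-dien-1-yl]-1,2-dioxolan-3-yl]acetic acid. Numbered from the carboxyl carbon, C1 and C2 form the acetic acid arm, C3–C4–C5 are the ring carbons with the O–O bond joining C3 and C5, and C6 leads to C7, which carries a methyl group. C8–C11 are methylenes, C12=C13 and C16=C17 are E alkenes, and C17 carries the phenyl ring. There are three stereocentres. C3 and C5 are fully substituted peroxy carbons whose methyl groups are cis, so the arms C2 and C6 are cis as well. C7 (R) lies outside the ring, 1,3 to C5, where the ring cannot control it. The O–O bond excludes catalytic hydrogenation, low-valent metals, strong hydride donors and carbon radicals placed β or γ to it. The β-peroxy carboxyl unit (C1–C2–C3–O) opens by E1cB elimination once an enolate forms at C2. The difficulty is to set two oxygen-bearing quaternary centres, separated by one CH2, in a cis relationship and in one absolute sense with no neighbouring stereocentre to lean on. The strategy rests on the fact that C3 and C5 have the same substituents (methyl, peroxy oxygen, C4, one CH2 arm). The fragment C2–C3(CH3)(O)–C4–C5(CH3)(O)–C6 is therefore mirror-symmetric, corresponds to acetylacetone 1 plus a peroxide unit, and becomes the meso bicycle 8 when C2 and C6 are joined through one extra carbon.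

## Retrosynthetic reasoning

**C1 ester and C12=C13.** The acid 42 is taken back to its methyl ester 41, so that the carboxyl group is masked during the chain work. The isolated E alkene C12=C13 is then cut by a Julia–Kocienski disconnection into aldehyde 32 and sulfone 39. This is the best place to cut because 39 is achiral, peroxide-free and already carries the E styrenyl alkene from 33 (with two carbons from 34). It also means that the peroxide meets both alkenes only at the very end, when no reduction remains to be done.

**C8–C9.** Aldehyde 32 is cut between C8 and C9 into the α-methyl aldehyde 25 and the four-carbon phosphonium salt 27 (from 26). The forward Wittig reaction gives alkene 29, which is saturated by metal-free hydrogen transfer at a stage where it is the only alkene in the molecule. This is why the chain is grown in two stages and not attached in one piece.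

**C7–CH3 and C6–C7.** Aldehyde 25 goes back through alcohol 24 to imide 23, whose C7 methyl group is removed to give 21. The forward methylation of the chelated imide enolate sets C7 under control of the auxiliary 14, the only practical source of control for a centre the ring cannot influence. Imide 21 comes from enimide 20 by saturation, and 20 is cut at C6=C7 into the ring aldehyde 13 and the stabilised ylide 19 (from 14 and 15). The neutral ylide is chosen so that aldehyde 13 never meets a base or a metal alkoxide.

**Differentiating the arms.** Aldehyde 13 comes from hydroxy ester 12, and 12 from the bridged lactone 11 by methanolysis. Reconnecting C1 to C6 and removing the inserted oxygen gives the meso ketone 10. In the forward direction an enantioselective Baeyer–Villiger oxidation decides which of the two enantiotopic CH2 groups migrates. This single event makes one arm the C1 carboxyl and the other the C6 carbinol, and fixes the absolute configuration of C3 and C5 together. Ketone 10 comes from alkene 8 by ozonolysis.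

**C2–C3 and C5–C6 (key disconnection).** In 8 the two bonds from the peroxy carbons to the CH2 arms are cut. This leaves the bis-peroxyketal 3 as a double electrophile and the bis-allylsilane 6 as a double nucleophile. The cut is made here because it removes both quaternary centres in one step and because the one-carbon tether in 8 only allows cis bridging. The forward reaction must run two successive allylations of peroxycarbenium ions, the second one intramolecular.

**Precursors.** Bis-ketal 3 comes from 1 through the cyclic bis-hemiperketal 2. Bis-silane 6 comes from dichloride 4 by double in situ Grignard silylation.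

## Alternatives that were turned down

**Alternative 1:** The ring bonds C4–C5 and O–C3 are cut. C5 with its methyl group and the C6–C12 chain then come from a methyl ketone made from (R)-citronellal A3 and activated as the methoxy triethylsilylperoxy ketal A2. C1–C4 come from the homoallylic silyl ether A4. In the forward step a tin Lewis acid ionises A2 to an open-chain peroxycarbenium ion. The 1,1-disubstituted alkene of A4 adds through its CH2 terminus (C4–C5), and the tertiary cation at C3 is captured by the peroxy oxygen with loss of the silyl group (O–C3) to give dioxolane A1.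
- For it: C7 arrives from the chiral pool, so no auxiliary and no enolate chemistry next to a peroxide are needed. This annulation type is established in intermolecular form, and the route is convergent and several steps shorter. On precedent, step count and C7 it is stronger than the chosen route.
- Against it: C3 and C5 are both created with nothing to tell their faces apart (methyl against a CH2 chain at each), and C7 is too remote to bias either. All four C3/C5 combinations are to be expected, and the wanted one differs from the rest only in remote relationships, so separation would be difficult and most material lost.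
- Comparison: it is weak on the one problem that defines the target. The chosen route spends more steps, but 8 can only be cis and the absolute sense is chosen by a catalyst at 11.

**Alternative 2:** C3–C4 and O–C5 are cut as in a peroxycarbenium–alkene annulation, but the two partners are tied together by an ether oxygen between C1 and C6. The precursor is A6, a methoxy silylperoxy ketal whose chain ends in a methallyl ether. A Lewis acid ionises A6, and the tethered alkene attacks through its CH2 terminus (C3–C4, closing an oxepane in a 7-endo mode). The tertiary cation at C5 is then trapped by the peroxy oxygen (O–C5) to give the bridged ether A5.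
- For it: the tether enforces cis bridging as surely as the carbocycle of 8. The two arms come out already differentiated, so no ozonolysis or Baeyer–Villiger step is needed, and oxidation of the less hindered O–CH2 group of A5 would lead to racemic 11 in fewer steps. The annulation is also closer to established reactivity than the chosen key step.
- Against it: A5 is chiral and would form as a racemate, since nothing in A6 can induce asymmetry, so half the material is lost to a resolution. The seven-membered closure has to compete with elimination and intermolecular reaction. The ether oxygen and the allylic C–O bond are themselves Lewis-basic or ionisable, and the later ether oxidation must discriminate two O–CH2 groups next to an O–O bond.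
- Comparison: the chosen route passes through a meso compound, so all of it can in principle be converted into one enantiomer, and its ring closure is six-membered.

**Alternative 3:** The O–C5 bond is cut in the bicyclic iodide A7. This goes back to the cyclohexenyl hydroperoxide A10, to 1,5-dimethylcyclohexa-1,4-diene A9 and to m-xylene A8. An electrophilic iodine source activates the ring alkene of A10, and the hydroperoxide oxygen adds across the ring to the methyl-bearing alkene carbon, anti to iodine, to give A7.
- For it: the starting material is the cheapest of all, the carbocycle with both methyl groups is there from the start, and the ring enforces cis bridging. Each stage is a known reaction type. Dehydroiodination and cleavage of the resulting ring alkene would give two arms of unequal length without a Baeyer–Villiger step. On cost and on precedent for the single steps it is stronger than the chosen route.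
- Against it: A9 has two doubly allylic CH2 groups and should revert to A8 under radical hydroperoxidation conditions, and only one of its two equivalent alkenes may react. A10 is racemic with no evident enantioselective entry, so A7 is racemic. The elimination needs base next to the peroxide, and the cleavage gives two aldehydes that still have to be told apart.
- Comparison: it is equal on cis control but weaker on absolute configuration. The chosen route keeps the mirror symmetry until a catalyst breaks it at the stage of 10.

Key step: step 4

Assumption: which Baeyer–Villiger monooxygenase of a screening panel gives lactone 11 and not its mirror image is taken to be settled by screening, since the cyclohexanone and cyclopentanone monooxygenase types commonly give opposite enantiomers from meso ketones. Compounds 2, 3 and 8–10 are low-molecular-weight peroxides and are meant to be made on small scale behind a shield.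

## Route

Step 1
Reactants: 1 acetylacetone (pentane-2,4-dione)
Product: 2 3,5-dimethyl-1,2-dioxolane-3,5-diol (interconverting cis/trans mixture)
Conditions: 30% aq. H2O2 (1.05 equiv), Et2O, 0 °C → rt
Reagents that add atoms: hydrogen peroxide, OO
Why: Double hemiperketalisation: the peroxide adds to one carbonyl group and the resulting hydroperoxide closes onto the second (5-exo), a known reaction of this diketone; the stereochemistry is irrelevant because both centres are ionised later.

Step 2
Reactants: 2 3,5-dimethyl-1,2-dioxolane-3,5-diol
Product: 3 3,5-dimethoxy-3,5-dimethyl-1,2-dioxolane (cis/trans mixture, used as such)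
Conditions: MeOH, p-TsOH (cat.), 3 Å molecular sieves, 0 °C → rt
Reagents that add atoms: methanol, CO
Why: Acid-catalysed exchange of hemiperketal OH for OMe through peroxycarbenium ions, the known way from 3-hydroxy- to 3-alkoxy-1,2-dioxolanes; both diastereomers are carried on.

Step 3
Reactants: 4 3-chloro-2-(chloromethyl)prop-1-ene
Product: 6 2-methylidenepropane-1,3-diylbis(trimethylsilane), via mono-silylated allyl chloride 5 (not isolated)
Conditions: Mg (2.5 equiv), Me3SiCl (2.5 equiv), THF, reflux, slow addition of 4
Reagents that add atoms: chlorotrimethylsilane, C[Si](C)(C)Cl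
Why: In situ Grignard formation and silylation (Barbier type), run twice; trapping each allylmagnesium species as it forms suppresses Wurtz coupling.

Step 4
Reactants: 3 3,5-dimethoxy-3,5-dimethyl-1,2-dioxolane; 6 2-methylidenepropane-1,3-diylbis(trimethylsilane)
Product: 8 (1R,5S)-1,5-dimethyl-3-methylidene-6,7-dioxabicyclo[3.2.1]octane (meso), via mono-allylated methoxydioxolane 7 (not isolated)
Conditions: TiCl4 (2.2 equiv), CH2Cl2 (0.02 M), −78 → −40 °C; aq. NaHCO3
Reagents that add atoms: none
Why: Proposed new method: TiCl4 should ionise one methoxy group of 3 to a cyclic peroxycarbenium ion, which the =CH2 terminus of 6 attacks with loss of one Me3Si group to give 7, a new 2-substituted allylsilane held on the ring. Ionisation of the second ketal then lets this tethered allylsilane attack, again through its CH2 terminus, and loss of the second silyl group leaves the exocyclic methylene. The closest known reaction types are the Lewis acid allylation of 3-alkoxy-1,2-dioxolanes by allylsilanes (Hosomi–Sakurai type on a peroxycarbenium ion) and [3+3] annulations of 6 with 1,3-dielectrophiles; what is new is running both on a bis-peroxyketal in one operation. The one ring that closes is the cyclohexane, by C–C bond formation in a 6-endo-trig mode at the allylsilane π bond (exo with respect to the C=O+ bond of the cation), which turns the dioxolane into the 6,7-dioxabicyclo[3.2.1]octane. The two bridgehead stereocentres are controlled by the tether: the three-atom arm on the first carbon can reach the planar cation at the second only from its own face, so only cis bridging is possible and both diastereomers of 3 and of 7 converge. Because 8 is meso, no absolute control is needed here. The step needs the intramolecular capture of the second cation to outrun attack by a second molecule of 6; the proximity of the internal nucleophile, high dilution and no large excess of 6 should secure this.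

Step 5
Reactants: 8 (1R,5S)-1,5-dimethyl-3-methylidene-6,7-dioxabicyclo[3.2.1]octane
Product: 10 (1R,5S)-1,5-dimethyl-6,7-dioxabicyclo[3.2.1]octan-3-one (meso), via spiro ozonide 9 (not isolated)
Conditions: O3, CH2Cl2, −78 °C; then Me2S, −78 °C → rt
Reagents that add atoms: ozone, [O-][O+]=O
Why: Ozonolysis of the 1,1-disubstituted alkene with reductive work-up; the di-tertiary peroxide is inert to ozone and to the sulfide, and no base is present that could open the β-peroxy ketone.

Step 6
Reactants: 10 (1R,5S)-1,5-dimethyl-6,7-dioxabicyclo[3.2.1]octan-3-one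
Product: 11 (1S,6R)-1,6-dimethyl-3,7,8-trioxabicyclo[4.2.1]nonan-4-one
Conditions: cyclohexanone monooxygenase (panel enzyme selected by screening), NADP+ (cat.), glucose dehydrogenase, D-glucose, air, phosphate buffer pH 7.0, 25 °C
Reagents that add atoms: dioxygen, O=O
Why: Enzymatic Baeyer–Villiger desymmetrisation of a meso bridged ketone, a known use of these monooxygenases. The active site decides which enantiotopic CH2 migrates, which fixes both quaternary centres in the absolute sense needed; neutral pH avoids β-elimination.

Step 7
Reactants: 11 (1S,6R)-1,6-dimethyl-3,7,8-trioxabicyclo[4.2.1]nonan-4-one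
Product: 12 methyl 2-[(3R,5S)-5-(hydroxymethyl)-3,5-dimethyl-1,2-dioxolan-3-yl]acetate
Conditions: MeOH, camphorsulfonic acid (cat.), 0 °C → rt; solid NaHCO3, filter
Reagents that add atoms: methanol, CO
Why: Acid-catalysed methanolysis of the seven-membered lactone (transesterification); acid and not alkoxide is used so that no enolate forms next to the peroxide.

Step 8
Reactants: 12 methyl 2-[(3R,5S)-5-(hydroxymethyl)-3,5-dimethyl-1,2-dioxolan-3-yl]acetate
Product: 13 methyl 2-[(3R,5S)-5-formyl-3,5-dimethyl-1,2-dioxolan-3-yl]acetate
Conditions: Dess–Martin periodinane, CH2Cl2, 0 °C → rt; used at once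
Reagents that add atoms: none
Why: Dess–Martin oxidation of a neopentyl-type primary alcohol under neutral conditions; the aldehyde has no α-hydrogen and cannot epimerise, but it is not stored.

Step 9
Reactants: 14 (4S)-4-benzyl-1,3-oxazolidin-2-one; 15 bromoacetyl bromide
Product: 17 (4S)-4-benzyl-3-(2-bromoacetyl)-1,3-oxazolidin-2-one, via lithium oxazolidinide 16 (not isolated)
Conditions: n-BuLi, THF, −78 °C; then 15, −78 °C
Reagents that add atoms: none
Why: N-Acylation of the lithiated auxiliary with an acid bromide, a standard preparation of N-acyl oxazolidinones.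

Step 10
Reactants: 17 (4S)-4-benzyl-3-(2-bromoacetyl)-1,3-oxazolidin-2-one
Product: 19 (4S)-4-benzyl-3-[2-(triphenyl-λ5-phosphanylidene)acetyl]-1,3-oxazolidin-2-one, via phosphonium bromide 18 (not isolated)
Conditions: PPh3, toluene, rt; then aq. Na2CO3, CH2Cl2, 0 °C
Reagents that add atoms: triphenylphosphine, c1ccc(cc1)P(c1ccccc1)c1ccccc1
Why: SN2 quaternisation of the phosphine, then deprotonation of the acidic acyl-phosphonium salt with mild base to the stabilised, isolable ylide; carbonate is chosen so that the imide is not hydrolysed.

Step 11
Reactants: 13 methyl 2-[(3R,5S)-5-formyl-3,5-dimethyl-1,2-dioxolan-3-yl]acetate; 19 (4S)-4-benzyl-3-[2-(triphenyl-λ5-phosphanylidene)acetyl]-1,3-oxazolidin-2-one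
Product: 20 methyl 2-[(3R,5S)-5-{(1E)-3-[(4S)-4-benzyl-2-oxo-1,3-oxazolidin-3-yl]-3-oxoprop-1-en-1-yl}-3,5-dimethyl-1,2-dioxolan-3-yl]acetate
Conditions: toluene, rt → 50 °C
Reagents that add atoms: none
Why: Wittig reaction of a stabilised ylide, E-selective and run without base or metal salts. No free alkoxide is formed next to the peroxide and the β-peroxy ester is not enolised.

Step 12
Reactants: 20 the enimide from step 11
Product: 21 methyl 2-[(3R,5R)-5-{3-[(4S)-4-benzyl-2-oxo-1,3-oxazolidin-3-yl]-3-oxopropyl}-3,5-dimethyl-1,2-dioxolan-3-yl]acetate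
Conditions: KO2CN=NCO2K, AcOH, MeOH/CH2Cl2, 0 °C → rt, repeated until complete
Reagents that add atoms: none
Why: Diimide reduction (concerted syn transfer of H2) saturates the electron-poor C6=C7 alkene and leaves the O–O bond intact, which catalytic hydrogenation would not; the medium is weakly acidic.

Step 13
Reactants: 21 the saturated imide from step 12
Product: 23 methyl 2-[(3R,5R)-5-{(2S)-3-[(4S)-4-benzyl-2-oxo-1,3-oxazolidin-3-yl]-2-methyl-3-oxopropyl}-3,5-dimethyl-1,2-dioxolan-3-yl]acetate, via sodium Z-enolate 22 (not isolated)
Conditions: NaN(SiMe3)2 (1.05 equiv), THF, −78 °C; MeI, −78 → −50 °C; AcOH quench at −78 °C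
Reagents that add atoms: iodomethane, CI
Why: Evans alkylation: the chelated Z-enolate is methylated on the face opposite the benzyl group, which gives the (2S) centre here; this becomes (R) at C7 of the target once C8 loses its oxygen. The imide is several pKa units more acidic than the methyl ester, so one equivalent of base at −78 °C should leave the β-peroxy ester untouched.

Step 14
Reactants: 23 the methylated imide from step 13
Product: 24 methyl 2-[(3R,5R)-5-[(2S)-3-hydroxy-2-methylpropyl]-3,5-dimethyl-1,2-dioxolan-3-yl]acetate
Conditions: NaBH4, THF/H2O (4:1), 0 °C → rt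
Reagents that add atoms: none
Why: Reductive cleavage of the N-acyl oxazolidinone at the exocyclic carbonyl by borohydride in wet THF; methyl ester and dialkyl peroxide are not reduced under these conditions and the auxiliary is recovered.

Step 15
Reactants: 24 the alcohol from step 14
Product: 25 methyl 2-[(3R,5R)-3,5-dimethyl-5-[(2S)-2-methyl-3-oxopropyl]-1,2-dioxolan-3-yl]acetate
Conditions: Dess–Martin periodinane, CH2Cl2, 0 °C; used at once
Reagents that add atoms: none
Why: Dess–Martin oxidation under non-basic conditions, chosen to keep the α-methyl stereocentre at C7 from epimerising.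

Step 16
Reactants: 26 (4-bromobutoxy)(tert-butyl)dimethylsilane
Product: 27 {4-[tert-butyl(dimethyl)silyl]oxybutyl}triphenylphosphonium bromide
Conditions: PPh3, MeCN, reflux
Reagents that add atoms: triphenylphosphine, c1ccc(cc1)P(c1ccccc1)c1ccccc1
Why: SN2 quaternisation of the phosphine by a primary bromide.

Step 17
Reactants: 25 the aldehyde from step 15; 27 {4-[tert-butyl(dimethyl)silyl]oxybutyl}triphenylphosphonium bromide
Product: 29 methyl 2-[(3R,5R)-5-[(2S,3Z)-7-{[tert-butyl(dimethyl)silyl]oxy}-2-methylhept-3-en-1-yl]-3,5-dimethyl-1,2-dioxolan-3-yl]acetate, via phosphorus ylide 28 (not isolated)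
Conditions: 27, NaN(SiMe3)2 (slightly less than 27), THF, −78 → 0 °C; then 25, −78 °C → rt
Reagents that add atoms: none
Why: Wittig reaction of a non-stabilised ylide forms C8=C9; the geometry is of no consequence because the alkene is reduced next. The fast, cold addition to the aldehyde should outrun epimerisation at C7 and enolisation of the ester.

Step 18
Reactants: 29 the Z-alkene from step 17
Product: 30 methyl 2-[(3R,5R)-5-[(2R)-7-{[tert-butyl(dimethyl)silyl]oxy}-2-methylheptyl]-3,5-dimethyl-1,2-dioxolan-3-yl]acetate
Conditions: KO2CN=NCO2K, AcOH, MeOH/CH2Cl2, rt, repeated until complete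
Reagents that add atoms: none
Why: Diimide reduction of the only alkene present, without touching the peroxide; any silyl ether lost to the acetic acid is simply the next intermediate.

Step 19
Reactants: 30 the silyl ether from step 18
Product: 31 methyl 2-[(3R,5R)-5-[(2R)-7-hydroxy-2-methylheptyl]-3,5-dimethyl-1,2-dioxolan-3-yl]acetate
Conditions: HF·pyridine, THF, 0 °C → rt
Reagents that add atoms: none
Why: Fluoride-mediated desilylation under weakly acidic conditions, which spares the β-peroxy ester that basic fluoride sources could open.

Step 20
Reactants: 31 the alcohol from step 19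
Product: 32 methyl 2-[(3R,5R)-3,5-dimethyl-5-[(2R)-2-methyl-7-oxoheptyl]-1,2-dioxolan-3-yl]acetate
Conditions: Dess–Martin periodinane, CH2Cl2, 0 °C → rt
Reagents that add atoms: none
Why: Dess–Martin oxidation of a primary alcohol to the aldehyde under neutral conditions.

Step 21
Reactants: 33 trans-cinnamyl chloride; 34 tert-butyl acetate
Product: 36 tert-butyl (4E)-5-phenylpent-4-enoate, via lithium ester enolate 35 (not isolated)
Conditions: 34, LiN(i-Pr)2, THF, −78 °C; then 33, DMPU, −78 → 0 °C
Reagents that add atoms: none
Why: Alkylation of a lithium ester enolate by an allylic chloride at the CH2 terminus, which keeps the styrene conjugated and E; the tert-butyl ester resists self-condensation.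

Step 22
Reactants: 36 tert-butyl (4E)-5-phenylpent-4-enoate
Product: 37 (4E)-5-phenylpent-4-en-1-ol
Conditions: LiAlH4, Et2O, 0 °C; Fieser work-up
Reagents that add atoms: none
Why: Hydride reduction of the ester to the primary alcohol; the isolated styrenyl alkene is not reduced.

Step 23
Reactants: 37 (4E)-5-phenylpent-4-en-1-ol
Product: 38 1-phenyl-5-{[(4E)-5-phenylpent-4-en-1-yl]sulfanyl}-1H-tetrazole
Conditions: 1-phenyl-1H-tetrazole-5-thiol, PPh3, DIAD, THF, 0 °C → rt
Reagents that add atoms: 1-phenyl-1H-tetrazole-5-thiol, Sc1nnnn1-c1ccccc1
Why: Mitsunobu thioetherification of an unhindered primary alcohol with an acidic heteroaryl thiol.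

Step 24
Reactants: 38 the sulfide from step 23
Product: 39 1-phenyl-5-{[(4E)-5-phenylpent-4-en-1-yl]sulfonyl}-1H-tetrazole
Conditions: (NH4)6Mo7O24·4H2O (cat.), 30% aq. H2O2, EtOH, 0 °C → rt
Reagents that add atoms: hydrogen peroxide, OO
Why: Molybdate-catalysed oxidation of sulfide to sulfone, which is selective for sulfur over the disubstituted alkene where a peracid would not be.

Step 25
Reactants: 32 the aldehyde from step 20; 39 the sulfone from step 24
Product: 41 methyl 2-[(3R,5R)-3,5-dimethyl-5-[(2R,7E,11E)-2-methyl-12-phenyldodeca-7,11-dien-1-yl]-1,2-dioxolan-3-yl]acetate, via potassium sulfonyl carbanion 40 (not isolated)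
Conditions: 39, KN(SiMe3)2, DME, −60 °C; then 32, −60 °C → rt
Reagents that add atoms: none
Why: Julia–Kocienski olefination: addition of the metalated phenyltetrazolyl sulfone, Smiles rearrangement and loss of SO2 form C12=C13, with the potassium/DME combination favouring E for two unbranched partners. The carbanion is made first and consumed by the aldehyde, so the ester sees little free base.

Step 26
Reactants: 41 the methyl ester from step 25
Product: 42 2-[(3R,5R)-3,5-dimethyl-5-[(2R,7E,11E)-2-methyl-12-phenyldodeca-7,11-dien-1-yl]-1,2-dioxolan-3-yl]acetic acid (target)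
Conditions: LiOH, THF/H2O (3:1), 0 °C; then 1 M HCl to pH 3
Reagents that add atoms: lithium hydroxide, [Li+].[OH-]
Why: Saponification by hydroxide attack at the ester carbonyl, which is faster at 0 °C than deprotonation at C2; the carboxylate formed is no longer prone to β-elimination of the peroxide.

## Compound list

1 | acetylacetone (pentane-2,4-dione) | CC(=O)CC(C)=O | starting material
2 | 3,5-dimethyl-1,2-dioxolane-3,5-diol (interconverting cis/trans mixture) | CC1(O)CC(C)(O)OO1 | intermediate
3 | 3,5-dimethoxy-3,5-dimethyl-1,2-dioxolane (cis/trans mixture; cis (3R,5S) isomer drawn) | CO[C@]1(C)C[C@](C)(OC)OO1 | intermediate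
4 | 3-chloro-2-(chloromethyl)prop-1-ene | C=C(CCl)CCl | starting material
5 | [2-(chloromethyl)prop-2-en-1-yl]trimethylsilane | C=C(CCl)C[Si](C)(C)C | intermediate
6 | 2-methylidenepropane-1,3-diylbis(trimethylsilane) | C=C(C[Si](C)(C)C)C[Si](C)(C)C | intermediate
7 | 3-methoxy-3,5-dimethyl-5-{2-[(trimethylsilyl)methyl]prop-2-en-1-yl}-1,2-dioxolane (both diastereomers) | COC1(C)CC(C)(CC(=C)C[Si](C)(C)C)OO1 | intermediate
8 | (1R,5S)-1,5-dimethyl-3-methylidene-6,7-dioxabicyclo[3.2.1]octane (meso) | C=C1C[C@]2(C)C[C@](C)(C1)OO2 | intermediate
9 | spiro-1,2,4-trioxolane (secondary ozonide) at C3 of 8, both epimers at the spiro carbon | C1OC2(OO1)C[C@]3(C)C[C@](C)(C2)OO3 | intermediate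
10 | (1R,5S)-1,5-dimethyl-6,7-dioxabicyclo[3.2.1]octan-3-one (meso) | O=C1C[C@]2(C)C[C@](C)(C1)OO2 | intermediate
11 | (1S,6R)-1,6-dimethyl-3,7,8-trioxabicyclo[4.2.1]nonan-4-one | O=C1OC[C@]2(C)C[C@](C)(C1)OO2 | intermediate
12 | methyl 2-[(3R,5S)-5-(hydroxymethyl)-3,5-dimethyl-1,2-dioxolan-3-yl]acetate | OC[C@]1(C)C[C@](C)(CC(=O)OC)OO1 | intermediate
13 | methyl 2-[(3R,5S)-5-formyl-3,5-dimethyl-1,2-dioxolan-3-yl]acetate | O=C[C@]1(C)C[C@](C)(CC(=O)OC)OO1 | intermediate
14 | (4S)-4-benzyl-1,3-oxazolidin-2-one | O=C1N[C@@H](Cc2ccccc2)CO1 | starting material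
15 | bromoacetyl bromide | BrCC(Br)=O | starting material
16 | lithium (4S)-4-benzyl-2-oxo-1,3-oxazolidin-3-ide | [Li+].O=C1[N-][C@@H](Cc2ccccc2)CO1 | intermediate
17 | (4S)-4-benzyl-3-(2-bromoacetyl)-1,3-oxazolidin-2-one | O=C(CBr)N1C(=O)OC[C@@H]1Cc1ccccc1 | intermediate
18 | {2-[(4S)-4-benzyl-2-oxo-1,3-oxazolidin-3-yl]-2-oxoethyl}triphenylphosphonium bromide | O=C(C[P+](c1ccccc1)(c1ccccc1)c1ccccc1)N1C(=O)OC[C@@H]1Cc1ccccc1.[Br-] | intermediate
19 | (4S)-4-benzyl-3-[2-(triphenyl-λ5-phosphanylidene)acetyl]-1,3-oxazolidin-2-one | O=C(C=P(c1ccccc1)(c1ccccc1)c1ccccc1)N1C(=O)OC[C@@H]1Cc1ccccc1 | intermediate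
20 | methyl 2-[(3R,5S)-5-{(1E)-3-[(4S)-4-benzyl-2-oxo-1,3-oxazolidin-3-yl]-3-oxoprop-1-en-1-yl}-3,5-dimethyl-1,2-dioxolan-3-yl]acetate | O=C(/C=C/[C@]1(C)C[C@](C)(CC(=O)OC)OO1)N2C(=O)OC[C@@H]2Cc3ccccc3 | intermediate
21 | methyl 2-[(3R,5R)-5-{3-[(4S)-4-benzyl-2-oxo-1,3-oxazolidin-3-yl]-3-oxopropyl}-3,5-dimethyl-1,2-dioxolan-3-yl]acetate | O=C(CC[C@]1(C)C[C@](C)(CC(=O)OC)OO1)N2C(=O)OC[C@@H]2Cc3ccccc3 | intermediate
22 | sodium (Z)-enolate of 21 | [Na+].[O-]/C(=C\C[C@]1(C)C[C@](C)(CC(=O)OC)OO1)N2C(=O)OC[C@@H]2Cc3ccccc3 | intermediate
23 | methyl 2-[(3R,5R)-5-{(2S)-3-[(4S)-4-benzyl-2-oxo-1,3-oxazolidin-3-yl]-2-methyl-3-oxopropyl}-3,5-dimethyl-1,2-dioxolan-3-yl]acetate | C[C@H](C(=O)N2C(=O)OC[C@@H]2Cc3ccccc3)C[C@]1(C)C[C@](C)(CC(=O)OC)OO1 | intermediate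
24 | methyl 2-[(3R,5R)-5-[(2S)-3-hydroxy-2-methylpropyl]-3,5-dimethyl-1,2-dioxolan-3-yl]acetate | C[C@H](CO)C[C@]1(C)C[C@](C)(CC(=O)OC)OO1 | intermediate
25 | methyl 2-[(3R,5R)-3,5-dimethyl-5-[(2S)-2-methyl-3-oxopropyl]-1,2-dioxolan-3-yl]acetate | C[C@H](C=O)C[C@]1(C)C[C@](C)(CC(=O)OC)OO1 | intermediate
26 | (4-bromobutoxy)(tert-butyl)dimethylsilane | CC(C)(C)[Si](C)(C)OCCCCBr | starting material
27 | {4-[tert-butyl(dimethyl)silyl]oxybutyl}triphenylphosphonium bromide | CC(C)(C)[Si](C)(C)OCCCC[P+](c1ccccc1)(c1ccccc1)c1ccccc1.[Br-] | intermediate
28 | tert-butyl(dimethyl)[4-(triphenyl-λ5-phosphanylidene)butoxy]silane | CC(C)(C)[Si](C)(C)OCCCC=P(c1ccccc1)(c1ccccc1)c1ccccc1 | intermediate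
29 | methyl 2-[(3R,5R)-5-[(2S,3Z)-7-{[tert-butyl(dimethyl)silyl]oxy}-2-methylhept-3-en-1-yl]-3,5-dimethyl-1,2-dioxolan-3-yl]acetate | C[C@H](/C=C\CCCO[Si](C)(C)C(C)(C)C)C[C@]1(C)C[C@](C)(CC(=O)OC)OO1 | intermediate
30 | methyl 2-[(3R,5R)-5-[(2R)-7-{[tert-butyl(dimethyl)silyl]oxy}-2-methylheptyl]-3,5-dimethyl-1,2-dioxolan-3-yl]acetate | C[C@H](CCCCCO[Si](C)(C)C(C)(C)C)C[C@]1(C)C[C@](C)(CC(=O)OC)OO1 | intermediate
31 | methyl 2-[(3R,5R)-5-[(2R)-7-hydroxy-2-methylheptyl]-3,5-dimethyl-1,2-dioxolan-3-yl]acetate | C[C@H](CCCCCO)C[C@]1(C)C[C@](C)(CC(=O)OC)OO1 | intermediate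
32 | methyl 2-[(3R,5R)-3,5-dimethyl-5-[(2R)-2-methyl-7-oxoheptyl]-1,2-dioxolan-3-yl]acetate | C[C@H](CCCCC=O)C[C@]1(C)C[C@](C)(CC(=O)OC)OO1 | intermediate
33 | trans-cinnamyl chloride, [(1E)-3-chloroprop-1-en-1-yl]benzene | ClC/C=C/c1ccccc1 | starting material
34 | tert-butyl acetate | CC(=O)OC(C)(C)C | starting material
35 | lithium 1-tert-butoxyethen-1-olate | [Li+].C=C([O-])OC(C)(C)C | intermediate
36 | tert-butyl (4E)-5-phenylpent-4-enoate | CC(C)(C)OC(=O)CC/C=C/c1ccccc1 | intermediate
37 | (4E)-5-phenylpent-4-en-1-ol | OCCC/C=C/c1ccccc1 | intermediate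
38 | 1-phenyl-5-{[(4E)-5-phenylpent-4-en-1-yl]sulfanyl}-1H-tetrazole | c1ccccc1/C=C/CCCSc1nnnn1-c1ccccc1 | intermediate
39 | 1-phenyl-5-{[(4E)-5-phenylpent-4-en-1-yl]sulfonyl}-1H-tetrazole | O=S(=O)(CCC/C=C/c1ccccc1)c1nnnn1-c1ccccc1 | intermediate
40 | potassium salt of 39 (α-sulfonyl carbanion) | [K+].[CH-](CC/C=C/c1ccccc1)S(=O)(=O)c1nnnn1-c1ccccc1 | intermediate
41 | methyl 2-[(3R,5R)-3,5-dimethyl-5-[(2R,7E,11E)-2-methyl-12-phenyldodeca-7,11-dien-1-yl]-1,2-dioxolan-3-yl]acetate | C[C@H](CCCC/C=C/CC/C=C/c1ccccc1)C[C@]1(C)C[C@](C)(CC(=O)OC)OO1 | intermediate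
42 | 2-[(3R,5R)-3,5-dimethyl-5-[(2R,7E,11E)-2-methyl-12-phenyldodeca-7,11-dien-1-yl]-1,2-dioxolan-3-yl]acetic acid | C[C@H](CCCC/C=C/CC/C=C/c1ccccc1)C[C@]1(C)C[C@](C)(CC(=O)O)OO1 | target

## Step count and least certain steps

Total: 26 steps. Longest linear sequence: 18 steps (1, 2, 4–8, 11–15, 17–20, 25, 26). The side branches are step 3 (bis-silane), steps 9–10 (ylide), step 16 (phosphonium salt) and steps 21–24 (sulfone).

**Step 4 (key step, beyond known chemistry).** What is most likely to go wrong is capture of the second peroxycarbenium ion by another molecule of 6, which would give open bis-allylated dioxolanes instead of ring closure. Protodesilylation of 7 by adventitious acid before it cyclises is a second risk, and Lewis acid-induced heterolysis of the O–O bond a third. The fallback uses only known reaction types and gives up the bicycle. It sets out from 3. One methoxy group is replaced by the silyl ketene acetal 1-methoxy-1-(trimethylsilyloxy)ethene under TiCl4, the known reaction of 3-alkoxy-1,2-dioxolanes with such nucleophiles. This should give methyl 2-(5-methoxy-3,5-dimethyl-1,2-dioxolan-3-yl)acetate F1. The second methoxy group is replaced in the same way by 2-(trimethylsilyloxy)propene to give the keto ester methyl 2-[3,5-dimethyl-5-(2-oxopropyl)-1,2-dioxolan-3-yl]acetate F2. This forms as a cis/trans mixture with no useful bias, and the racemic cis isomer is separated by chromatography. Baeyer–Villiger oxidation with CF3CO3H (the primary alkyl group migrates in preference to methyl) gives the acetate methyl 2-[5-(acetoxymethyl)-3,5-dimethyl-1,2-dioxolan-3-yl]acetate F3. Acid methanolysis then gives racemic 12, that is 12 together with its enantiomer methyl 2-[(3S,5R)-5-(hydroxymethyl)-3,5-dimethyl-1,2-dioxolan-3-yl]acetate F4. The racemate is taken through steps 8 and 11, where the enantiomeric aldehyde methyl 2-[(3S,5R)-5-formyl-3,5-dimethyl-1,2-dioxolan-3-yl]acetate F5 accompanies 13. The (S)-auxiliary of 19 turns the two series into 20 and its ring diastereomer F6, which are separated by chromatography. The fallback comes back to the route at 20.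

**Step 6 (enantioselective Baeyer–Villiger oxidation).** The enzyme may not accept the peroxide-bridged ketone, may give the lactone in the mirror-image sense or with low selectivity, or may turn over so slowly that 10 loses the peroxide by β-elimination in the buffer. The fallback sets out from 10 and gives up desymmetrisation for resolution. Baeyer–Villiger oxidation with mCPBA (CH2Cl2, Na2HPO4) gives the racemic lactone, 11 together with (1R,6S)-1,6-dimethyl-3,7,8-trioxabicyclo[4.2.1]nonan-4-one F7. Steps 7, 8 and 11 are run on the racemate, passing through F4 and F5 beside 12 and 13. The diastereomer F6 is removed from 20 by chromatography or crystallisation, and the fallback comes back at 20.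

**Step 11 (Wittig reaction of the α-peroxy aldehyde).** The neutral ylide may react too slowly with the neopentyl-type aldehyde. Aldehyde 13 may then decompose on warming, by nucleophilic addition followed by cleavage of the C5–C6 bond with loss of the O–O bond. The fallback sets out from 17. Arbuzov reaction with triethyl phosphite gives diethyl {2-[(4S)-4-benzyl-2-oxo-1,3-oxazolidin-3-yl]-2-oxoethyl}phosphonate F8. The more nucleophilic phosphonate anion is then used in a Horner–Wadsworth–Emmons reaction with 13 under Masamune–Roush conditions (LiCl, i-Pr2NEt, MeCN, 0 °C), and the fallback comes back at 20.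

**Step 13 (methylation next to the peroxide).** Base may deprotonate C2 of the ester and open the dioxolane by β-elimination, the imide enolate may attack the O–O bond, or facial selectivity may be incomplete. The fallback avoids strong base and sets out from 13. Wittig reaction with the stabilised ylide 2-(triphenylphosphoranylidene)propanal gives the enal methyl 2-[(3R,5S)-3,5-dimethyl-5-[(1E)-2-methyl-3-oxoprop-1-en-1-yl]-1,2-dioxolan-3-yl]acetate F9. An ene-reductase of the old yellow enzyme family, chosen for the (S) sense at the α-carbon and coupled to an alcohol dehydrogenase with cofactor recycling, reduces the C=C bond and then the aldehyde. The fallback comes back at 24 and skips steps 11–14.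

**Step 25 (Julia–Kocienski olefination).** The basic sulfonyl carbanion may enolise the β-peroxy ester and open the ring, and E selectivity may be eroded. The fallback sets out from 31 and moves the saponification forward. LiOH in THF/H2O gives the hydroxy acid 2-[(3R,5R)-5-[(2R)-7-hydroxy-2-methylheptyl]-3,5-dimethyl-1,2-dioxolan-3-yl]acetic acid F10. Dess–Martin oxidation gives the aldehyde acid 2-[(3R,5R)-3,5-dimethyl-5-[(2R)-2-methyl-7-oxoheptyl]-1,2-dioxolan-3-yl]acetic acid F11. This is treated with two equivalents of 40, the first of which only forms the carboxylate, and a carboxylate is not enolised under these conditions. The fallback comes back at 42.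

**Step 26 (saponification).** Hydroxide may act as a base at C2 and trigger retro-oxa-Michael opening of the dioxolane. The fallback sets out from 41 and replaces hydroxide by an esterase (pig liver esterase, phosphate buffer pH 7, rt), which hydrolyses the methyl ester at neutral pH. It comes back at 42 and makes no new compound.

## Further compounds

F1 | step 4 | methyl 2-(5-methoxy-3,5-dimethyl-1,2-dioxolan-3-yl)acetate (diastereomer mixture) | COC(=O)CC1(C)CC(C)(OC)OO1
F2 | step 4 | methyl 2-[(3R*,5S*)-3,5-dimethyl-5-(2-oxopropyl)-1,2-dioxolan-3-yl]acetate (racemic cis isomer, one enantiomer drawn) | CC(=O)C[C@]1(C)C[C@](C)(CC(=O)OC)OO1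
F3 | step 4 | methyl 2-[(3R*,5S*)-5-(acetoxymethyl)-3,5-dimethyl-1,2-dioxolan-3-yl]acetate (racemic cis isomer, one enantiomer drawn) | CC(=O)OC[C@]1(C)C[C@](C)(CC(=O)OC)OO1
F4 | step 4 | methyl 2-[(3S,5R)-5-(hydroxymethyl)-3,5-dimethyl-1,2-dioxolan-3-yl]acetate (enantiomer of 12) | OC[C@@]1(C)C[C@@](C)(CC(=O)OC)OO1
F5 | step 4 | methyl 2-[(3S,5R)-5-formyl-3,5-dimethyl-1,2-dioxolan-3-yl]acetate (enantiomer of 13) | O=C[C@@]1(C)C[C@@](C)(CC(=O)OC)OO1
F6 | step 4 | methyl 2-[(3S,5R)-5-{(1E)-3-[(4S)-4-benzyl-2-oxo-1,3-oxazolidin-3-yl]-3-oxoprop-1-en-1-yl}-3,5-dimethyl-1,2-dioxolan-3-yl]acetate (ring diastereomer of 20) | O=C(/C=C/[C@@]1(C)C[C@@](C)(CC(=O)OC)OO1)N2C(=O)OC[C@@H]2Cc3ccccc3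
F7 | step 6 | (1R,6S)-1,6-dimethyl-3,7,8-trioxabicyclo[4.2.1]nonan-4-one (enantiomer of 11) | O=C1OC[C@@]2(C)C[C@@](C)(C1)OO2
F8 | step 11 | diethyl {2-[(4S)-4-benzyl-2-oxo-1,3-oxazolidin-3-yl]-2-oxoethyl}phosphonate | CCOP(=O)(CC(=O)N1C(=O)OC[C@@H]1Cc1ccccc1)OCC
F9 | step 13 | methyl 2-[(3R,5S)-3,5-dimethyl-5-[(1E)-2-methyl-3-oxoprop-1-en-1-yl]-1,2-dioxolan-3-yl]acetate | O=C/C(C)=C/[C@]1(C)C[C@](C)(CC(=O)OC)OO1
F10 | step 25 | 2-[(3R,5R)-5-[(2R)-7-hydroxy-2-methylheptyl]-3,5-dimethyl-1,2-dioxolan-3-yl]acetic acid | C[C@H](CCCCCO)C[C@]1(C)C[C@](C)(CC(=O)O)OO1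
F11 | step 25 | 2-[(3R,5R)-3,5-dimethyl-5-[(2R)-2-methyl-7-oxoheptyl]-1,2-dioxolan-3-yl]acetic acid | C[C@H](CCCCC=O)C[C@]1(C)C[C@](C)(CC(=O)O)OO1
F0 | step 26 | none | none
A1 | alternative 1 | (6R)-7-[(3R,5S)-5-{2-[tert-butyl(diphenyl)silyl]oxyethyl}-3,5-dimethyl-1,2-dioxolan-3-yl]-6-methylheptyl 2,2-dimethylpropanoate | C[C@H](CCCCCOC(=O)C(C)(C)C)C[C@]1(C)C[C@](C)(CCO[Si](c2ccccc2)(c2ccccc2)C(C)(C)C)OO1
A2 | alternative 1 | (6R)-8-methoxy-6-methyl-8-(triethylsilylperoxy)nonyl 2,2-dimethylpropanoate (both epimers at the ketal carbon) | C[C@H](CCCCCOC(=O)C(C)(C)C)CC(C)(OC)OO[Si](CC)(CC)CC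
A3 | alternative 1 | (R)-citronellal, (3R)-3,7-dimethyloct-6-enal | C[C@H](CCC=C(C)C)CC=O
A4 | alternative 1 | tert-butyl[(3-methylbut-3-en-1-yl)oxy]diphenylsilane | C=C(C)CCO[Si](c1ccccc1)(c1ccccc1)C(C)(C)C
A5 | alternative 2 | (1S,6S)-1,6-dimethyl-3,7,8-trioxabicyclo[4.2.1]nonane (needed enantiomer; formed as the racemate) | C1OC[C@]2(C)C[C@](C)(C1)OO2
A6 | alternative 2 | triethyl{[2-methoxy-4-(2-methylprop-2-en-1-yloxy)butan-2-yl]peroxy}silane (racemic) | C=C(C)COCCC(C)(OC)OO[Si](CC)(CC)CC
A7 | alternative 3 | 2-iodo-1,5-dimethyl-6,7-dioxabicyclo[3.2.1]octane, iodine anti to the peroxide (needed enantiomer; formed as the racemate) | C1[C@H](I)[C@]2(C)C[C@](C)(C1)OO2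
A8 | alternative 3 | m-xylene, 1,3-dimethylbenzene | Cc1cccc(C)c1
A9 | alternative 3 | 1,5-dimethylcyclohexa-1,4-diene | CC1=CCC=C(C)C1
A10 | alternative 3 | 1,3-dimethylcyclohex-3-en-1-yl hydroperoxide (racemic) | CC1=CCCC(C)(OO)C1
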